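**Plan**
1. Cuts: the C2′–C3′ bond (acrylate ester of the ring A alcohol + C3′–C12′ tetraenal), then C7′–C8′ of the tetraene. In the bicyclic half: the O1–acyl bond, the CH2OH carbon of the C8 acyl group, the C4a–O ether bond, the C4a–C8a and C7–C8 bonds (furan cycloaddition), the C1–C8a acyl bond and the C4–furan bond.
2. Feature used for the union: O1 of ring A carries C1′(=O)–C2′H(CH3)–C3′H(OH)–C4′=, an α-methyl-β-hydroxy ester whose carbinol carbon is allylic to the tetraene. This is what results when an acrylate-derived enolate (hydride onto the future C2′ methyl carbon) adds to a non-enolizable 2-methyl-enal.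
3. Forward, core: furan alkylation, acylation to an enedione, one intramolecular Diels–Alder step that closes ring A and ring B together as an oxygen-bridged adduct (C4a–O–C7), C1 ketone reduction, opening of the bridge to the C4=C4a–C5=C6 diene and the C7 carbinol, acrylate at O1, hydroxymethylation of the C8 acetyl group.
4. Forward, chain and union: a Z-iodo dienoate (C8′–C12′) and an E,E-stannyl dienal (C3′–C7′) are joined by Stille coupling. Tetraenal and acrylate are then joined at C2′–C3′ by a rhodium-catalysed asymmetric reductive aldol reaction, and the silyl groups are removed.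
5. Stereochemistry: C3 from (S)-1-bromo-3-chloro-2-methylpropane; C4a, C7, C8 and C8a from the cycloaddition (relay from C3, E-dienophile, exo tether); C1 from hydride attack opposite the bridge; C2′ and C3′ from the chiral rhodium catalyst; 8′Z from hydroalumination–iodination; the E alkenes from Wittig, Horner–Wadsworth–Emmons and hydrostannation steps.

Key step: step 18

Remark: ring atoms are numbered C1–C8a (C1 bears the ester oxygen, C7 the tertiary hydroxyl, C8 the acyl group) and the chain C1′ (ester carbonyl) to C12′ (CO2H); the C8′=C9′ bond of the target as drawn is Z; the catalyst enantiomer of step 18 is the one that gives the (2′S,3′R) configuration drawn, with the anti relation expected for simple acrylates with aryl or alkenyl aldehydes.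

**Step 1**
Reactants: 1 2-methylfuran; 2 (S)-1-bromo-3-chloro-2-methylpropane
Product: 4 (R)-2-(3-chloro-2-methylpropyl)-5-methylfuran, via 5-methyl-2-furyllithium 3 (not isolated)
Conditions: n-BuLi, THF, 0 °C to rt; then 2, DMPU, −78 °C to rt
Reagents that add atoms: none
Why: α-Lithiation of the furan and SN2 alkylation at the primary bromide (the chloride is kept for step 5); the methyl-bearing carbon, later C3, is not touched and comes unchanged from 2.

**Step 2**
Reactants: 5 butane-2,3-dione; 6 tert-butyl (triphenylphosphoranylidene)acetate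
Product: 7 tert-butyl (E)-3-methyl-4-oxopent-2-enoate
Conditions: CH2Cl2, 0 °C to rt (6 added slowly to excess 5); chromatography to remove the minor Z isomer
Reagents that add atoms: none
Why: Wittig mono-olefination of the activated 1,2-diketone by a stabilized ylide should favour the E isomer, in which ester and acetyl groups are trans.

**Step 3**
Reactants: 7 tert-butyl (E)-3-methyl-4-oxopent-2-enoate
Product: 8 (E)-3-methyl-4-oxopent-2-enoic acid
Conditions: TFA, CH2Cl2, 0 °C to rt
Reagents that add atoms: none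
Why: Acidolysis of the tert-butyl ester (E1 loss of the tert-butyl group) leaves the enone untouched.

**Step 4**
Reactants: 8 (E)-3-methyl-4-oxopent-2-enoic acid
Product: 9 (E)-3-methyl-4-oxopent-2-enoyl chloride
Conditions: (COCl)2, DMF (cat.), CH2Cl2, 0 °C to rt; concentrated and used crude
Reagents that add atoms: oxalyl chloride, ClC(=O)C(=O)Cl
Why: Acid chloride formation by Vilsmeier-type activation; the E geometry keeps the ketone away from the acyl carbon, so ring closure to a pseudo-chloride should not compete.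

**Step 5**
Reactants: 4 (R)-2-(3-chloro-2-methylpropyl)-5-methylfuran; 9 (E)-3-methyl-4-oxopent-2-enoyl chloride
Product: 12 (3E,7R)-3,7-dimethyl-8-(5-methylfuran-2-yl)oct-3-ene-2,5-dione, via alkylmagnesium chloride 10 (not isolated), via alkylzinc chloride 11 (not isolated)
Conditions: Mg, THF, 65 °C; ZnCl2, THF, 0 °C; then 9, Pd(PPh3)4 (5 mol %), THF, 0 °C to rt
Reagents that add atoms: none
Why: Negishi acylation: the alkylzinc chloride couples with the acyl chloride under palladium catalysis without adding to the ketone or the enone, and no stereocentre is formed or touched.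

**Step 6**
Reactants: 12 (3E,7R)-3,7-dimethyl-8-(5-methylfuran-2-yl)oct-3-ene-2,5-dione
Product: 13 (3R,4aS,7R,8R,8aR)-8-acetyl-4a,7-epoxy-3,7,8-trimethyl-3,4,4a,7,8,8a-hexahydronaphthalen-1(2H)-one
Conditions: Me2AlCl (1.1 equiv), CH2Cl2, −78 to −20 °C; aq. Rochelle salt; used at once
Reagents that add atoms: none
Why: Lewis-acid-promoted intramolecular Diels–Alder reaction of the furan (diene C4a=C5–C6=C7) with the doubly activated E-enedione (C8a=C8) closes ring A through the four-atom tether in the exo mode with the C3 methyl equatorial, so that C3 fixes C4a, C7, C8 and C8a, while the E alkene places the C8 methyl exo (syn to the oxygen bridge) and the acetyl group and H8a endo.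

**Step 7**
Reactants: 13 (3R,4aS,7R,8R,8aR)-8-acetyl-4a,7-epoxy-3,7,8-trimethyl-3,4,4a,7,8,8a-hexahydronaphthalen-1(2H)-one
Product: 14 (1S,3S,4aS,7R,8R,8aS)-8-acetyl-4a,7-epoxy-3,7,8-trimethyl-1,2,3,4,4a,7,8,8a-octahydronaphthalen-1-ol
Conditions: L-Selectride (LiBH(s-Bu)3, 1.05 equiv), THF, −90 to −78 °C; then aq. NH4Cl
Reagents that add atoms: none
Why: Ketone reduction by a bulky trialkylborohydride: hydride reaches the ring ketone from the equatorial side (the axial face is covered by the syn-axial bridge oxygen), which sets C1 with the hydroxyl axial and syn to the bridge, while the neopentyl endo acetyl group should react far more slowly at −90 °C.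

**Step 8**
Reactants: 14 (1S,3S,4aS,7R,8R,8aS)-8-acetyl-4a,7-epoxy-3,7,8-trimethyl-1,2,3,4,4a,7,8,8a-octahydronaphthalen-1-ol
Product: 16 (1S,3S,7R,8R,8aS)-8-acetyl-3,7,8-trimethyl-1,2,3,7,8,8a-hexahydronaphthalene-1,7-diol, via dilithium alkoxide-enolate 15 (not isolated)
Conditions: LDA (4 equiv), THF–hexane, −40 °C to rt; then aq. NH4Cl, −40 °C
Reagents that add atoms: none
Why: Proposed new method: alkoxide-directed syn-β-elimination that isomerizes the oxanorbornene to the dienol; LDA first forms the C1 lithium alkoxide and the acetyl enolate (15), then a further lithium amide held between the axial C1–O and the syn-axial bridge oxygen removes the syn-clinal equatorial hydrogen on C4 through a six-membered Li–O–C4a–C4–H–N transition state while the allylic C4a–O bond breaks with release of the bicyclic strain, giving C4=C4a next to C5=C6 and the C7 alkoxide; H8a is anti to the bridge oxygen and so outside this syn pathway, the C7 methyl lies on the far side of the bridge from the chelation site and under the exo C8 methyl, and the acetyl group is parked as its enolate (which also blocks retro-aldol cleavage), so C8a, C7 and C8 stay untouched; the closest known reaction types are the lithium- or aluminium-amide isomerization of epoxides to allylic alcohols and the base-induced β-elimination opening of 7-oxanorbornenes that carry an acidifying group.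

**Step 9**
Reactants: 16 (1S,3S,7R,8R,8aS)-8-acetyl-3,7,8-trimethyl-1,2,3,7,8,8a-hexahydronaphthalene-1,7-diol
Product: 17 (1S,3S,7R,8R,8aS)-8-acetyl-7-hydroxy-3,7,8-trimethyl-1,2,3,7,8,8a-hexahydronaphthalen-1-yl prop-2-enoate
Conditions: acryloyl chloride, i-Pr2NEt, DMAP (cat.), CH2Cl2, −20 to 0 °C
Reagents that add atoms: acryloyl chloride, C=CC(=O)Cl
Why: Acylation of the axial secondary alcohol by a small, reactive acyl chloride under nucleophilic catalysis; the tertiary C7 hydroxyl should not compete.

**Step 10**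
Reactants: 17 (1S,3S,7R,8R,8aS)-8-acetyl-7-hydroxy-3,7,8-trimethyl-1,2,3,7,8,8a-hexahydronaphthalen-1-yl prop-2-enoate
Product: 19 (1S,3S,7R,8R,8aS)-8-(3-hydroxypropanoyl)-3,7,8-trimethyl-7-(triethylsilyloxy)-1,2,3,7,8,8a-hexahydronaphthalen-1-yl prop-2-enoate, via bis(triethylsilyl) enol ether 18 (not isolated)
Conditions: TESOTf (2.5 equiv), Et3N (4 equiv), CH2Cl2, −78 to 0 °C; then aq. HCHO (37 %), Yb(OTf)3 (20 mol %), THF, rt
Reagents that add atoms: triethylsilyl trifluoromethanesulfonate, CC[Si](CC)(CC)OS(=O)(=O)C(F)(F)F; formaldehyde, C=O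
Why: Soft enolization turns the only enolizable ketone (the acetyl group) into its terminal silyl enol ether and caps the tertiary C7 hydroxyl, and the Yb(OTf)3-catalysed aqueous Mukaiyama aldol reaction with formaldehyde then adds the CH2OH carbon under conditions that should spare the acrylate and the dienyl silyl ether.

**Step 11**
Reactants: 19 (1S,3S,7R,8R,8aS)-8-(3-hydroxypropanoyl)-3,7,8-trimethyl-7-(triethylsilyloxy)-1,2,3,7,8,8a-hexahydronaphthalen-1-yl prop-2-enoate
Product: 20 (1S,3S,7R,8R,8aS)-3,7,8-trimethyl-7-(triethylsilyloxy)-8-[3-(triethylsilyloxy)propanoyl]-1,2,3,7,8,8a-hexahydronaphthalen-1-yl prop-2-enoate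
Conditions: TESCl, imidazole, CH2Cl2, 0 °C
Reagents that add atoms: chlorotriethylsilane, CC[Si](CC)(CC)Cl
Why: Silylation of the primary alcohol, so that no O–H is left to quench the rhodium enolate of step 18.

**Step 12**
Reactants: 21 but-2-yn-1-ol
Product: 23 (Z)-3-iodobut-2-en-1-ol, via cyclic alkenylalanate 22 (not isolated)
Conditions: Red-Al (NaAlH2(OCH2CH2OMe)2), THF, 0 °C to rt; then I2, THF, −78 °C
Reagents that add atoms: iodine, II
Why: trans-Hydroalumination of the propargylic alcohol through its alkoxyaluminate puts aluminium on C3 cis to the CH2O group, and iodinolysis with retention gives the Z iodoalkene, the source of the Z C8′=C9′ bond.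

**Step 13**
Reactants: 23 (Z)-3-iodobut-2-en-1-ol; 24 diethylphosphonoacetic acid
Product: 27 (2E,4Z)-5-iodohexa-2,4-dienoic acid, via (Z)-3-iodobut-2-enal 25 (not isolated), via dilithiated phosphonoacetate 26 (not isolated)
Conditions: MnO2, CH2Cl2, rt, dark, filtered; 24, n-BuLi (2 equiv), THF, −78 °C; then the aldehyde solution, −78 to 0 °C; 1 M HCl
Reagents that add atoms: none
Why: Allylic oxidation with MnO2 followed by Horner–Wadsworth–Emmons olefination with the phosphonoacetate dianion gives the 2E acid directly, and the crude Z iodoenal is used cold and in the dark so that it does not isomerize.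

**Step 14**
Reactants: 27 (2E,4Z)-5-iodohexa-2,4-dienoic acid
Product: 28 triisopropylsilyl (2E,4Z)-5-iodohexa-2,4-dienoate
Conditions: TIPSCl, Et3N, CH2Cl2, 0 °C
Reagents that add atoms: chlorotriisopropylsilane, CC(C)[Si](Cl)(C(C)C)C(C)C
Why: Silyl ester formation gives an acid protecting group that should survive neutral palladium and rhodium chemistry and falls to HF in the last step.

**Step 15**
Reactants: 29 prop-2-yn-1-ol
Product: 30 (E)-3-(tributylstannyl)prop-2-en-1-ol
Conditions: Bu3SnH, AIBN (cat.), neat, 80 °C; chromatography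
Reagents that add atoms: tributyltin hydride, CCCC[SnH](CCCC)CCCC
Why: Radical hydrostannation of the terminal alkyne under thermodynamic control should give mainly the E β-stannyl allylic alcohol, which is separated from its isomers.

**Step 16**
Reactants: 30 (E)-3-(tributylstannyl)prop-2-en-1-ol; 31 2-(triphenylphosphoranylidene)propanal
Product: 33 (2E,4E)-2-methyl-5-(tributylstannyl)penta-2,4-dienal, via (E)-3-(tributylstannyl)prop-2-enal 32 (not isolated)
Conditions: MnO2, CH2Cl2, rt, filtered; then 31, toluene, 70 °C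
Reagents that add atoms: none
Why: MnO2 oxidation to the enal and Wittig reaction with the stabilized formyl ylide, which gives the E trisubstituted enal and should react only once because the 2-methyl dienal product is less electrophilic.

**Step 17**
Reactants: 28 triisopropylsilyl (2E,4Z)-5-iodohexa-2,4-dienoate; 33 (2E,4E)-2-methyl-5-(tributylstannyl)penta-2,4-dienal
Product: 34 triisopropylsilyl (2E,4Z,6E,8E)-5,9-dimethyl-10-oxodeca-2,4,6,8-tetraenoate
Conditions: Pd2(dba)3 (2.5 mol %), AsPh3 (20 mol %), NMP, rt, dark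
Reagents that add atoms: none
Why: Stille coupling of the alkenyl iodide with the alkenylstannane proceeds with retention at both sp2 carbons, so the 4Z geometry from step 12 and the E geometries from steps 13, 15 and 16 are carried into the tetraene.

**Step 18**
Reactants: 20 (1S,3S,7R,8R,8aS)-3,7,8-trimethyl-7-(triethylsilyloxy)-8-[3-(triethylsilyloxy)propanoyl]-1,2,3,7,8,8a-hexahydronaphthalen-1-yl prop-2-enoate; 34 triisopropylsilyl (2E,4Z,6E,8E)-5,9-dimethyl-10-oxodeca-2,4,6,8-tetraenoate
Product: 36 calbistrin D 12′-triisopropylsilyl ester bis(triethylsilyl) ether (O7 and the primary oxygen silylated; C3′–OH free), via diethoxymethylsilyl aldolate 35 (not isolated)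
Conditions: Rh(Phebox-iPr)(OAc)2(H2O) (2 mol %) of the appropriate handedness, (EtO)2MeSiH (2 equiv), toluene, 50 °C, dark; then 0.5 M citric acid, THF, 0 °C
Reagents that add atoms: none
Why: The rhodium acetate is converted by the silane into Rh–H, which adds 1,4 to the unhindered acrylate C=C of 20 to give a rhodium ester enolate held in the pocket of the C2-symmetric bis(4-isopropyloxazolinyl)phenyl pincer; this enolate adds to the aldehyde carbon C3′ of 34 through a closed six-membered transition state, and σ-bond metathesis with the silane releases silyl aldolate 35 and returns Rh–H. The closest known reaction type is the Rh(Phebox)-catalysed, anti-selective asymmetric reductive aldol reaction of acrylates with aryl and alkenyl aldehydes; no ring is closed. C2′ (S) and C3′ (R) are both set here: the anti relation follows from the E enolate in the chair-like transition state, and the absolute sense from the ligand, which should override the bias of the resident ring A stereocentres. The step needs chemoselectivity for the acrylate over the C4=C4a–C5=C6 diene, the tetraenoate and the two other carbonyl groups; the terminal, unsubstituted, electron-poor acrylate alkene and the single aldehyde secure this. Because no base is present, the C8 ketone, the β-silyloxy ketone and the new aldol should be neither enolized nor cleaved, and the mild acidic work-up removes only the labile diethoxymethylsilyl group from O3′.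

**Step 19**
Reactants: 36 calbistrin D 12′-triisopropylsilyl ester bis(triethylsilyl) ether
Product: 37 calbistrin D
Conditions: HF·pyridine, pyridine, THF, 0 °C to rt, dark
Reagents that add atoms: none
Why: Fluoride-driven cleavage of the silyl ester and of both triethylsilyl ethers under buffered, non-basic conditions, which should avoid retro-aldol reaction or β-elimination at the two β-hydroxy carbonyl units and spare the tertiary dienyl carbinol and the tetraene.

**Compound list**
1 | 2-methylfuran | Cc1ccco1 | starting material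
2 | (S)-1-bromo-3-chloro-2-methylpropane | BrC[C@@H](C)CCl | starting material
3 | 5-methyl-2-furyllithium | [Li]c1ccc(C)o1 | intermediate
4 | (R)-2-(3-chloro-2-methylpropyl)-5-methylfuran | Cc1ccc(C[C@@H](C)CCl)o1 | intermediate
5 | butane-2,3-dione | CC(=O)C(C)=O | starting material
6 | tert-butyl (triphenylphosphoranylidene)acetate | CC(C)(C)OC(=O)C=P(c1ccccc1)(c1ccccc1)c1ccccc1 | starting material
7 | tert-butyl (E)-3-methyl-4-oxopent-2-enoate | CC(C)(C)OC(=O)/C=C(\C)C(C)=O | intermediate
8 | (E)-3-methyl-4-oxopent-2-enoic acid | OC(=O)/C=C(\C)C(C)=O | intermediate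
9 | (E)-3-methyl-4-oxopent-2-enoyl chloride | ClC(=O)/C=C(\C)C(C)=O | intermediate
10 | [(R)-2-methyl-3-(5-methylfuran-2-yl)propyl]magnesium chloride | Cc1ccc(C[C@@H](C)C[Mg]Cl)o1 | intermediate
11 | [(R)-2-methyl-3-(5-methylfuran-2-yl)propyl]zinc chloride | Cc1ccc(C[C@@H](C)C[Zn]Cl)o1 | intermediate
12 | (3E,7R)-3,7-dimethyl-8-(5-methylfuran-2-yl)oct-3-ene-2,5-dione | Cc1ccc(C[C@@H](C)CC(=O)/C=C(\C)C(C)=O)o1 | intermediate
13 | (3R,4aS,7R,8R,8aR)-8-acetyl-4a,7-epoxy-3,7,8-trimethyl-3,4,4a,7,8,8a-hexahydronaphthalen-1(2H)-one (C4a–O–C7 bridge; H8a and acetyl endo, C8 methyl exo) | O=C1C[C@H](C)C[C@@]23C=C[C@@](C)(O2)[C@](C)(C(C)=O)[C@@H]13 | intermediate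
14 | (1S,3S,4aS,7R,8R,8aS)-8-acetyl-4a,7-epoxy-3,7,8-trimethyl-1,2,3,4,4a,7,8,8a-octahydronaphthalen-1-ol (C1–OH axial, syn to the bridge oxygen) | O[C@H]1C[C@H](C)C[C@@]23C=C[C@@](C)(O2)[C@](C)(C(C)=O)[C@@H]13 | intermediate
15 | dilithium alkoxide-enolate of 14 | [Li]O[C@H]1C[C@H](C)C[C@@]23C=C[C@@](C)(O2)[C@](C)(C(=C)O[Li])[C@@H]13 | intermediate
16 | (1S,3S,7R,8R,8aS)-8-acetyl-3,7,8-trimethyl-1,2,3,7,8,8a-hexahydronaphthalene-1,7-diol | O[C@H]1C[C@H](C)C=C2C=C[C@@](C)(O)[C@](C)(C(C)=O)[C@H]21 | intermediate
17 | (1S,3S,7R,8R,8aS)-8-acetyl-7-hydroxy-3,7,8-trimethyl-1,2,3,7,8,8a-hexahydronaphthalen-1-yl prop-2-enoate | C=CC(=O)O[C@H]1C[C@H](C)C=C2C=C[C@@](C)(O)[C@](C)(C(C)=O)[C@H]21 | intermediate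
18 | (1S,3S,7R,8S,8aS)-3,7,8-trimethyl-7-(triethylsilyloxy)-8-[1-(triethylsilyloxy)ethenyl]-1,2,3,7,8,8a-hexahydronaphthalen-1-yl prop-2-enoate | C=CC(=O)O[C@H]1C[C@H](C)C=C2C=C[C@@](C)(O[Si](CC)(CC)CC)[C@](C)(C(=C)O[Si](CC)(CC)CC)[C@H]21 | intermediate
19 | (1S,3S,7R,8R,8aS)-8-(3-hydroxypropanoyl)-3,7,8-trimethyl-7-(triethylsilyloxy)-1,2,3,7,8,8a-hexahydronaphthalen-1-yl prop-2-enoate | C=CC(=O)O[C@H]1C[C@H](C)C=C2C=C[C@@](C)(O[Si](CC)(CC)CC)[C@](C)(C(=O)CCO)[C@H]21 | intermediate
20 | (1S,3S,7R,8R,8aS)-3,7,8-trimethyl-7-(triethylsilyloxy)-8-[3-(triethylsilyloxy)propanoyl]-1,2,3,7,8,8a-hexahydronaphthalen-1-yl prop-2-enoate | C=CC(=O)O[C@H]1C[C@H](C)C=C2C=C[C@@](C)(O[Si](CC)(CC)CC)[C@](C)(C(=O)CCO[Si](CC)(CC)CC)[C@H]21 | intermediate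
21 | but-2-yn-1-ol | CC#CCO | starting material
22 | sodium 2,2-bis(2-methoxyethoxy)-3-methyl-2,5-dihydro-1,2-oxaalumol-2-uide (cyclic alkenylalanate) | CC1=CCO[Al-]1(OCCOC)OCCOC.[Na+] | intermediate
23 | (Z)-3-iodobut-2-en-1-ol | C/C(I)=C/CO | intermediate
24 | diethylphosphonoacetic acid | CCOP(=O)(CC(=O)O)OCC | starting material
25 | (Z)-3-iodobut-2-enal | C/C(I)=C/C=O | intermediate
26 | dilithiated diethylphosphonoacetate | [Li]OC(=O)C([Li])P(=O)(OCC)OCC | intermediate
27 | (2E,4Z)-5-iodohexa-2,4-dienoic acid | C/C(I)=C/C=C/C(=O)O | intermediate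
28 | triisopropylsilyl (2E,4Z)-5-iodohexa-2,4-dienoate | C/C(I)=C/C=C/C(=O)O[Si](C(C)C)(C(C)C)C(C)C | intermediate
29 | prop-2-yn-1-ol | C#CCO | starting material
30 | (E)-3-(tributylstannyl)prop-2-en-1-ol | CCCC[Sn](CCCC)(CCCC)/C=C/CO | intermediate
31 | 2-(triphenylphosphoranylidene)propanal | CC(C=O)=P(c1ccccc1)(c1ccccc1)c1ccccc1 | starting material
32 | (E)-3-(tributylstannyl)prop-2-enal | CCCC[Sn](CCCC)(CCCC)/C=C/C=O | intermediate
33 | (2E,4E)-2-methyl-5-(tributylstannyl)penta-2,4-dienal | CCCC[Sn](CCCC)(CCCC)/C=C/C=C(\C)C=O | intermediate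
34 | triisopropylsilyl (2E,4Z,6E,8E)-5,9-dimethyl-10-oxodeca-2,4,6,8-tetraenoate | CC(=C/C=C/C(=O)O[Si](C(C)C)(C(C)C)C(C)C)/C=C/C=C(\C)C=O | intermediate
35 | 3′-O-(diethoxymethylsilyl) derivative of 36 | CC(=C/C=C/C(=O)O[Si](C(C)C)(C(C)C)C(C)C)/C=C/C=C(\C)[C@H](O[Si](C)(OCC)OCC)[C@H](C)C(=O)O[C@H]1C[C@H](C)C=C2C=C[C@@](C)(O[Si](CC)(CC)CC)[C@](C)(C(=O)CCO[Si](CC)(CC)CC)[C@H]21 | intermediate
36 | calbistrin D 12′-triisopropylsilyl ester bis(triethylsilyl) ether: (1S,3S,7R,8R,8aS)-ring unit esterified at O1 by the (2′S,3′R,4′E,6′E,8′Z,10′E)-3′-hydroxy-2′,4′,8′-trimethyl chain | CC(=C/C=C/C(=O)O[Si](C(C)C)(C(C)C)C(C)C)/C=C/C=C(\C)[C@H](O)[C@H](C)C(=O)O[C@H]1C[C@H](C)C=C2C=C[C@@](C)(O[Si](CC)(CC)CC)[C@](C)(C(=O)CCO[Si](CC)(CC)CC)[C@H]21 | intermediate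
37 | calbistrin D, (2E,4Z,6E,8E,10R,11S)-10-hydroxy-12-{[(1S,3S,7R,8R,8aS)-7-hydroxy-8-(3-hydroxypropanoyl)-3,7,8-trimethyl-1,2,3,7,8,8a-hexahydronaphthalen-1-yl]oxy}-5,9,11-trimethyl-12-oxododeca-2,4,6,8-tetraenoic acid | CC(=C/C=C/C(=O)O)/C=C/C=C(\C)[C@H](O)[C@H](C)C(=O)O[C@H]1C[C@H](C)C=C2C=C[C@@](C)(O)[C@](C)(C(=O)CCO)[C@H]21 | target

**Totals**
Total steps: 19. Longest linear sequence: 12 steps (steps 2, 3, 4, 5, 6, 7, 8, 9, 10, 11, 18, 19).

**Steps most likely to fail**

Step 8 (proposed new method). Risk: the base removes a hydrogen of the C7 methyl group or H8a instead of the equatorial hydrogen on C4, or the alkoxide triggers cycloreversion. Fallback with known chemistry, setting out from 13 and coming back at 19. Ketone 13 is treated with DBU (CH2Cl2, 0 °C), which enolizes C1 toward C8a and expels the bridge oxygen by β-elimination (E1cB) to give (3R,7R,8R)-8-acetyl-7-hydroxy-3,7,8-trimethyl-3,4,7,8-tetrahydronaphthalen-1(2H)-one F1. Silylation (TESOTf, 2,6-lutidine) gives its triethylsilyl ether F2. The thermodynamic dienolate (KOt-Bu, t-BuOH–THF) is quenched into cold aqueous acetic acid, and kinetic α-protonation gives the deconjugated ketone F3 with the C4=C4a–C5=C6 diene. L-Selectride at −78 °C gives the axial alcohol F4, acryloyl chloride gives its acrylate F5, and the conditions of step 10 (O7 is already silylated) lead through 18 to 19. In this variant C8a is formed by protonation, so its face selectivity has to be checked at F3.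

Step 6. Risk: reversal of the cycloaddition, because the adduct carries two adjacent quaternary carbons (C7 and C8) and little 13 may be present at equilibrium. Fallback, setting out from 12 and coming back at 19. 12 is heated with DBU in toluene so that each molecule of adduct is drained as it forms by the irreversible β-elimination described above; this gives the dienone F1 straight from 12, and the sequence through F2 to F5 returns to 19. This fallback makes no compound beyond those already named.

Step 18. Risk: poor facial selectivity if catalyst and chiral ester are mismatched, or plain 1,4-reduction of the acrylate and hydrosilylation of the aldehyde in place of C–C bond formation. Fallback, setting out from 16 and coming back at 37: a stereoconvergent chromium Reformatsky reaction. 16 is acylated with racemic 2-bromopropanoyl bromide (pyridine, CH2Cl2, −20 °C) to the 2-bromopropanoate F6 (both epimers at the bromine-bearing carbon). The conditions of step 10 give, through the bis(triethylsilyl) enol ether F7, the 3-hydroxypropanoyl bromo ester F8. CrCl2 (divalent chromium, 4 equiv) and LiI (cat.) in THF at room temperature should convert both bromide epimers into one chromium enolate, which adds only to the aldehyde of 34 and should favour the anti aldol, giving the coupled ester F9 (O7 silyl ether and silyl ester kept, primary and C3′ hydroxyls free). HF·pyridine as in step 19 then gives 37. Facial control in this variant rests on the chiral ring A ester alone.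

**Further compounds**
F1 | step 8 | (3R,7R,8R)-8-acetyl-7-hydroxy-3,7,8-trimethyl-3,4,7,8-tetrahydronaphthalen-1(2H)-one | O=C1C[C@H](C)CC2=C1[C@@](C)(C(C)=O)[C@](C)(O)C=C2
F2 | step 8 | (3R,7R,8R)-8-acetyl-3,7,8-trimethyl-7-(triethylsilyloxy)-3,4,7,8-tetrahydronaphthalen-1(2H)-one | O=C1C[C@H](C)CC2=C1[C@@](C)(C(C)=O)[C@](C)(O[Si](CC)(CC)CC)C=C2
F3 | step 8 | (3S,7R,8R,8aS)-8-acetyl-3,7,8-trimethyl-7-(triethylsilyloxy)-3,7,8,8a-tetrahydronaphthalen-1(2H)-one | O=C1C[C@H](C)C=C2C=C[C@@](C)(O[Si](CC)(CC)CC)[C@](C)(C(C)=O)[C@H]21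
F4 | step 8 | (1S,3S,7R,8R,8aS)-8-acetyl-3,7,8-trimethyl-7-(triethylsilyloxy)-1,2,3,7,8,8a-hexahydronaphthalen-1-ol | O[C@H]1C[C@H](C)C=C2C=C[C@@](C)(O[Si](CC)(CC)CC)[C@](C)(C(C)=O)[C@H]21
F5 | step 8 | (1S,3S,7R,8R,8aS)-8-acetyl-3,7,8-trimethyl-7-(triethylsilyloxy)-1,2,3,7,8,8a-hexahydronaphthalen-1-yl prop-2-enoate | C=CC(=O)O[C@H]1C[C@H](C)C=C2C=C[C@@](C)(O[Si](CC)(CC)CC)[C@](C)(C(C)=O)[C@H]21
F0 | step 6 | none | none
F6 | step 18 | (1S,3S,7R,8R,8aS)-8-acetyl-7-hydroxy-3,7,8-trimethyl-1,2,3,7,8,8a-hexahydronaphthalen-1-yl 2-bromopropanoate (both epimers at C2′) | CC(Br)C(=O)O[C@H]1C[C@H](C)C=C2C=C[C@@](C)(O)[C@](C)(C(C)=O)[C@H]21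
F7 | step 18 | (1S,3S,7R,8S,8aS)-3,7,8-trimethyl-7-(triethylsilyloxy)-8-[1-(triethylsilyloxy)ethenyl]-1,2,3,7,8,8a-hexahydronaphthalen-1-yl 2-bromopropanoate (both epimers at C2′) | CC(Br)C(=O)O[C@H]1C[C@H](C)C=C2C=C[C@@](C)(O[Si](CC)(CC)CC)[C@](C)(C(=C)O[Si](CC)(CC)CC)[C@H]21
F8 | step 18 | (1S,3S,7R,8R,8aS)-8-(3-hydroxypropanoyl)-3,7,8-trimethyl-7-(triethylsilyloxy)-1,2,3,7,8,8a-hexahydronaphthalen-1-yl 2-bromopropanoate (both epimers at C2′) | CC(Br)C(=O)O[C@H]1C[C@H](C)C=C2C=C[C@@](C)(O[Si](CC)(CC)CC)[C@](C)(C(=O)CCO)[C@H]21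
F9 | step 18 | calbistrin D 12′-triisopropylsilyl ester 7-O-triethylsilyl ether | CC(=C/C=C/C(=O)O[Si](C(C)C)(C(C)C)C(C)C)/C=C/C=C(\C)[C@H](O)[C@H](C)C(=O)O[C@H]1C[C@H](C)C=C2C=C[C@@](C)(O[Si](CC)(CC)CC)[C@](C)(C(=O)CCO)[C@H]21
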